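**Plan**

- Numbering: chroman O1–C8a (ring A aromatic, ring C the dihydropyran); quinone ring B is C1' (on C3), C2'=O, C3' (prenyl), C4'–OH, C5'=O, C6'–H.
- Retrosynthesis cuts, in order: the C5'=O oxygen (back to a resorcinol), the aromatic level of ring B, the C3'–prenyl bond, then C1'–C6' and C3'–C4' together (ring B opens to a methyl ketone on C3 plus methyl acrylate), then O1–C2, then the C3=C4 bond of an arylidene succinate.
- Enabling feature: C2'=O with its two α-carbons C1' and C3' is a hidden acetone unit and the C4' oxygen stands 1,3 to it, so ring B is a masked 4-substituted cyclohexane-1,3-dione. Its C3', between the two carbonyls, is the one site that takes the prenyl group cleanly before late aromatisation.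
- Forward: ring A is dressed (prenyl, OH, CHO); Stobbe condensation and asymmetric hydrogenation give the benzylsuccinate; lactone, then methyl ketone; ring C by Mitsunobu; ring B by Michael–Claisen [3+3]; C3'-prenylation, dehydrogenation, Teuber oxidation.
- Stereochemistry: the single centre C3 (R) is set by the rhodium/DuPhos hydrogenation and is never α to a carbonyl after step 7; the extra centre made in the key step is erased on aromatisation.

Key step: step 11

Remark: the target is taken as the 2-hydroxy-1,4-benzoquinone tautomer drawn; the (S,S) ligand in step 6 is assumed to give the R acid as with other arylidene succinate half-esters, and the mirror-image ligand is used if a test run shows the opposite sense.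

**Route**

Step 1
Reactants: 1 1,3-dimethoxybenzene; 2 1-bromo-3-methylbut-2-ene (prenyl bromide)
Product: 3 1,3-dimethoxy-2-(3-methylbut-2-en-1-yl)benzene
Conditions: n-BuLi (1.1 equiv), THF, 0 °C to rt; then 2, −78 °C to rt
Reagents that add atoms: none
Why: Directed ortho-metalation removes the hydrogen flanked by both methoxy groups and the aryllithium is alkylated by the primary allylic bromide (SN2), which places the ring A prenyl group between the carbons that become C5 and C7.

Step 2
Reactants: 3 1,3-dimethoxy-2-(3-methylbut-2-en-1-yl)benzene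
Product: 5 3,5-dimethoxy-4-(3-methylbut-2-en-1-yl)phenol, via aryl pinacol boronate 4 (not isolated)
Conditions: B2pin2 (1.0 equiv), [Ir(OMe)(cod)]2 (1.5 mol%), 4,4'-di-tert-butyl-2,2'-bipyridine (3 mol%), THF, 80 °C; then H2O2 (30%), aq. NaOH, 0 °C to rt; 1 M HCl
Reagents that add atoms: bis(pinacolato)diboron CC1(C)OB(OC1(C)C)B1OC(C)(C)C(C)(C)O1 (boron of 4); hydrogen peroxide OO (oxygen of 5)
Why: Iridium-catalysed C–H borylation is governed by sterics and should go to C5, the only ring position without an ortho substituent, and alkaline peroxide oxidation of the C–B bond (1,2-shift of the aryl group from boron to oxygen) then gives the symmetric phenol without touching the trisubstituted alkene.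

Step 3
Reactants: 5 3,5-dimethoxy-4-(3-methylbut-2-en-1-yl)phenol
Product: 6 1,3-dimethoxy-5-(methoxymethoxy)-2-(3-methylbut-2-en-1-yl)benzene
Conditions: MOMCl (1.3 equiv), iPr2NEt (1.5 equiv), CH2Cl2, 0 °C to rt
Reagents that add atoms: chloromethyl methyl ether COCCl
Why: Base-mediated O-alkylation of the phenol with the α-chloro ether gives the methoxymethyl ether, which is stable to the bases of steps 4 to 7 and directs the metalation of step 4.

Step 4
Reactants: 6 1,3-dimethoxy-5-(methoxymethoxy)-2-(3-methylbut-2-en-1-yl)benzene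
Product: 7 2,4-dimethoxy-6-(methoxymethoxy)-3-(3-methylbut-2-en-1-yl)benzaldehyde
Conditions: n-BuLi (1.2 equiv), TMEDA (1.2 equiv), THF, −20 to 0 °C; DMF (2 equiv), −78 °C to rt; H2O
Reagents that add atoms: N,N-dimethylformamide CN(C)C=O
Why: Directed ortho-metalation next to the OMOM group (the two ortho positions are equivalent by symmetry and each is also flanked by OMe) followed by formylation with DMF gives the aldehyde carbon that becomes C4.

Step 5
Reactants: 7 2,4-dimethoxy-6-(methoxymethoxy)-3-(3-methylbut-2-en-1-yl)benzaldehyde; 8 dimethyl succinate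
Product: 9 (3E)-4-[2,4-dimethoxy-6-(methoxymethoxy)-3-(3-methylbut-2-en-1-yl)phenyl]-3-(methoxycarbonyl)but-3-enoic acid
Conditions: 8 (1.5 equiv), KOtBu (1.6 equiv), t-BuOH/THF, 50 °C; then 1 M HCl to pH 3, 0 °C
Reagents that add atoms: none
Why: Stobbe condensation (aldol addition, lactonisation and E1cB ring opening to the carboxylate) joins the succinate carbons that become C2, C3, C1' and C2', and should give the E half-ester because the aryl group turns away from the ester in the ring-opening step.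

Step 6
Reactants: 9 (3E)-4-[2,4-dimethoxy-6-(methoxymethoxy)-3-(3-methylbut-2-en-1-yl)phenyl]-3-(methoxycarbonyl)but-3-enoic acid
Product: 10 (3R)-4-[2,4-dimethoxy-6-(methoxymethoxy)-3-(3-methylbut-2-en-1-yl)phenyl]-3-(methoxycarbonyl)butanoic acid
Conditions: [Rh(cod)((S,S)-Et-DuPhos)]BF4 (1 mol%), H2 (5 bar), NaOMe (0.1 equiv), MeOH, 25 °C
Reagents that add atoms: none
Why: Asymmetric hydrogenation of an itaconate-type alkene, in which the carboxylate and the alkene chelate the cationic rhodium centre and the chiral bisphosphine selects the alkene face, sets C3 as R, while the non-chelating trisubstituted prenyl alkene is expected to stay untouched.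

Step 7
Reactants: 10 (3R)-4-[2,4-dimethoxy-6-(methoxymethoxy)-3-(3-methylbut-2-en-1-yl)phenyl]-3-(methoxycarbonyl)butanoic acid
Product: 12 (4R)-4-{[2,4-dimethoxy-6-(methoxymethoxy)-3-(3-methylbut-2-en-1-yl)phenyl]methyl}oxolan-2-one, via hydroxy acid 11 (not isolated)
Conditions: LiOH (1.0 equiv), MeOH, 0 °C, evaporate; LiBH4 (2 equiv), THF, 0 °C to rt; then 1 M HCl to pH 2–3, 0 °C to rt
Reagents that add atoms: none
Why: LiBH4 reduces the methyl ester but not the lithium carboxylate, and acidification closes the γ-lactone (acid-catalysed lactonisation), after which the stereocentre is no longer α to a carbonyl group.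

Step 8
Reactants: 12 (4R)-4-{[2,4-dimethoxy-6-(methoxymethoxy)-3-(3-methylbut-2-en-1-yl)phenyl]methyl}oxolan-2-one
Product: 13 (4R)-4-{[6-hydroxy-2,4-dimethoxy-3-(3-methylbut-2-en-1-yl)phenyl]methyl}oxolan-2-one
Conditions: ZnBr2 (1 equiv), n-PrSH (2 equiv), CH2Cl2, 0 °C to rt
Reagents that add atoms: none
Why: ZnBr2 activates the acetal and the thiol captures the methoxymethyl cation (acetal exchange), which frees the phenol without acid strong enough to harm the prenyl group or to let the cation alkylate the electron-rich ring.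

Step 9
Reactants: 13 (4R)-4-{[6-hydroxy-2,4-dimethoxy-3-(3-methylbut-2-en-1-yl)phenyl]methyl}oxolan-2-one
Product: 14 (4R)-5-hydroxy-4-{[6-hydroxy-2,4-dimethoxy-3-(3-methylbut-2-en-1-yl)phenyl]methyl}pentan-2-one
Conditions: MeLi (2.2 equiv), THF, −78 °C; AcOH, −78 °C
Reagents that add atoms: methyllithium [Li]C
Why: Addition of MeLi to the γ-lactone stops at the tetrahedral lithium hemiketal at −78 °C (the first equivalent is used by the phenol), so that the quench releases the methyl ketone whose CH3 becomes C3' (nucleophilic acyl addition with ring opening).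

Step 10
Reactants: 14 (4R)-5-hydroxy-4-{[6-hydroxy-2,4-dimethoxy-3-(3-methylbut-2-en-1-yl)phenyl]methyl}pentan-2-one
Product: 15 1-[(3R)-5,7-dimethoxy-6-(3-methylbut-2-en-1-yl)-3,4-dihydro-2H-chromen-3-yl]propan-2-one
Conditions: PPh3 (1.3 equiv), DIAD (1.3 equiv), THF, 0 °C to rt
Reagents that add atoms: none
Why: Intramolecular Mitsunobu etherification, with the phenol as the acidic partner and the primary alcohol as the activated one (6-exo-tet), closes ring C without involving the stereocentre.

Step 11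
Reactants: 15 1-[(3R)-5,7-dimethoxy-6-(3-methylbut-2-en-1-yl)-3,4-dihydro-2H-chromen-3-yl]propan-2-one; 16 methyl acrylate
Product: 18 4-[(3R)-5,7-dimethoxy-6-(3-methylbut-2-en-1-yl)-3,4-dihydro-2H-chromen-3-yl]cyclohexane-1,3-dione (C4 epimers), via Michael adduct keto ester 17 (not isolated)
Conditions: KOtBu (2.2 equiv), THF, 0 °C; 16 (1.1 equiv) added slowly, 0 °C to rt; then 1 M HCl
Reagents that add atoms: none
Why: With KOtBu the ketone enolates equilibrate and the more substituted one (the CH2 between C3 and the carbonyl, the future C1') adds to methyl acrylate in a Michael reaction (bond C1'–C6'); keto ester 17 is then deprotonated at its methyl group (future C3') and this enolate attacks the ester carbonyl (future C4') in an intramolecular Claisen condensation, with loss of methoxide and irreversible deprotonation of the 1,3-dione pulling the sequence forward. The closest known reaction type is the consecutive Michael–Claisen [3+3] annulation of methyl ketones with acrylates to 4-substituted cyclohexane-1,3-diones. Ring B closes in the 6-exo-trig (enolexo) mode. The new centre C4 of the dione is formed without control, is epimerisable and disappears on aromatisation, while C3 of the chroman is β to the ketone, carries no leaving group and cannot be reached by enolisation. The step needs regioselectivity (Michael at CH2, Claisen at CH3): thermodynamic enolate control favours the substituted carbon as Michael donor, after that only the methyl group can close a six-membered ring, and slow addition of 16 keeps a second Michael addition down.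

Step 12
Reactants: 18 4-[(3R)-5,7-dimethoxy-6-(3-methylbut-2-en-1-yl)-3,4-dihydro-2H-chromen-3-yl]cyclohexane-1,3-dione; 19 3-methylbut-2-en-1-yl acetate (prenyl acetate)
Product: 20 4-[(3R)-5,7-dimethoxy-6-(3-methylbut-2-en-1-yl)-3,4-dihydro-2H-chromen-3-yl]-2-(3-methylbut-2-en-1-yl)cyclohexane-1,3-dione
Conditions: 19 (1.0 equiv), Pd(PPh3)4 (5 mol%), DBU (1.1 equiv), THF, 50 °C
Reagents that add atoms: none
Why: Tsuji–Trost allylation, in which the soft dione enolate attacks the 1,1-dimethyl-π-allyl palladium complex at its unsubstituted end, puts a linear prenyl group on C2 of the dione (C3'), and any O-prenyl enol ether is re-ionised by zerovalent palladium and funnelled to the C-alkylated product.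

Step 13
Reactants: 20 4-[(3R)-5,7-dimethoxy-6-(3-methylbut-2-en-1-yl)-3,4-dihydro-2H-chromen-3-yl]-2-(3-methylbut-2-en-1-yl)cyclohexane-1,3-dione
Product: 22 4-[(3R)-5,7-dimethoxy-6-(3-methylbut-2-en-1-yl)-3,4-dihydro-2H-chromen-3-yl]-2-(3-methylbut-2-en-1-yl)benzene-1,3-diol, via cyclohexenedione 21 (not isolated)
Conditions: LiN(iPr)2 (2.3 equiv), THF/DMPU, −78 to −40 °C; N-tert-butylbenzenesulfinimidoyl chloride (1.1 equiv), −78 °C; aq. NH4Cl
Reagents that add atoms: none
Why: Dehydrogenation of a ketone enolate with a sulfinimidoyl chloride, in which the dianion takes the sulfur at C6, intramolecular syn-elimination makes the C5=C6 bond and enedione 21 tautomerises to the resorcinol, needs no oxidant that could attack the two prenyl groups (sulfur transfer to C4 would lead to the same arene).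

Step 14
Reactants: 22 4-[(3R)-5,7-dimethoxy-6-(3-methylbut-2-en-1-yl)-3,4-dihydro-2H-chromen-3-yl]-2-(3-methylbut-2-en-1-yl)benzene-1,3-diol
Product: 23 2-hydroxy-5-[(3R)-5,7-dimethoxy-6-(3-methylbut-2-en-1-yl)-3,4-dihydro-2H-chromen-3-yl]-3-(3-methylbut-2-en-1-yl)cyclohexa-2,5-diene-1,4-dione
Conditions: ON(SO3K)2 (Fremy's salt, 2.5 equiv), KH2PO4 buffer (pH 6), acetone/H2O, 0 °C to rt
Reagents that add atoms: dipotassium nitrosodisulfonate [K+].[K+].[O]N(S(=O)(=O)[O-])S(=O)(=O)[O-]
Why: Teuber oxidation, in which the nitrosodisulfonate radical oxidises the phenol and delivers oxygen to C5', the only free position para to the 2'-OH and ortho to the 4'-OH, gives the 2-hydroxy-1,4-benzoquinone, while ring A has no free OH and the buffered medium leaves C3 untouched.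

**Compound list**

1 | 1,3-dimethoxybenzene | COc1cccc(OC)c1 | starting material
2 | 1-bromo-3-methylbut-2-ene | CC(C)=CCBr | starting material
3 | 1,3-dimethoxy-2-(3-methylbut-2-en-1-yl)benzene | COc1cccc(OC)c1CC=C(C)C | intermediate
4 | 2-[3,5-dimethoxy-4-(3-methylbut-2-en-1-yl)phenyl]-4,4,5,5-tetramethyl-1,3,2-dioxaborolane | COc1cc(B2OC(C)(C)C(C)(C)O2)cc(OC)c1CC=C(C)C | intermediate
5 | 3,5-dimethoxy-4-(3-methylbut-2-en-1-yl)phenol | COc1cc(O)cc(OC)c1CC=C(C)C | intermediate
6 | 1,3-dimethoxy-5-(methoxymethoxy)-2-(3-methylbut-2-en-1-yl)benzene | COCOc1cc(OC)c(CC=C(C)C)c(OC)c1 | intermediate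
7 | 2,4-dimethoxy-6-(methoxymethoxy)-3-(3-methylbut-2-en-1-yl)benzaldehyde | COCOc1cc(OC)c(CC=C(C)C)c(OC)c1C=O | intermediate
8 | dimethyl succinate | COC(=O)CCC(=O)OC | starting material
9 | (3E)-4-[2,4-dimethoxy-6-(methoxymethoxy)-3-(3-methylbut-2-en-1-yl)phenyl]-3-(methoxycarbonyl)but-3-enoic acid | COCOc1cc(OC)c(CC=C(C)C)c(OC)c1/C=C(\CC(=O)O)C(=O)OC | intermediate
10 | (3R)-4-[2,4-dimethoxy-6-(methoxymethoxy)-3-(3-methylbut-2-en-1-yl)phenyl]-3-(methoxycarbonyl)butanoic acid | COCOc1cc(OC)c(CC=C(C)C)c(OC)c1C[C@H](CC(=O)O)C(=O)OC | intermediate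
11 | (3R)-4-[2,4-dimethoxy-6-(methoxymethoxy)-3-(3-methylbut-2-en-1-yl)phenyl]-3-(hydroxymethyl)butanoic acid | COCOc1cc(OC)c(CC=C(C)C)c(OC)c1C[C@H](CC(=O)O)CO | intermediate
12 | (4R)-4-{[2,4-dimethoxy-6-(methoxymethoxy)-3-(3-methylbut-2-en-1-yl)phenyl]methyl}oxolan-2-one | COCOc1cc(OC)c(CC=C(C)C)c(OC)c1C[C@H]1COC(=O)C1 | intermediate
13 | (4R)-4-{[6-hydroxy-2,4-dimethoxy-3-(3-methylbut-2-en-1-yl)phenyl]methyl}oxolan-2-one | COc1cc(O)c(C[C@H]2COC(=O)C2)c(OC)c1CC=C(C)C | intermediate
14 | (4R)-5-hydroxy-4-{[6-hydroxy-2,4-dimethoxy-3-(3-methylbut-2-en-1-yl)phenyl]methyl}pentan-2-one | COc1cc(O)c(C[C@H](CC(C)=O)CO)c(OC)c1CC=C(C)C | intermediate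
15 | 1-[(3R)-5,7-dimethoxy-6-(3-methylbut-2-en-1-yl)-3,4-dihydro-2H-chromen-3-yl]propan-2-one | COc1cc2c(c(OC)c1CC=C(C)C)C[C@H](CC(C)=O)CO2 | intermediate
16 | methyl acrylate | C=CC(=O)OC | starting material
17 | methyl 4-[(3R)-5,7-dimethoxy-6-(3-methylbut-2-en-1-yl)-3,4-dihydro-2H-chromen-3-yl]-5-oxohexanoate (C4 epimers) | COc1cc2c(c(OC)c1CC=C(C)C)C[C@H](C(CCC(=O)OC)C(C)=O)CO2 | intermediate
18 | 4-[(3R)-5,7-dimethoxy-6-(3-methylbut-2-en-1-yl)-3,4-dihydro-2H-chromen-3-yl]cyclohexane-1,3-dione (C4 epimers) | COc1cc2c(c(OC)c1CC=C(C)C)C[C@H](C1CCC(=O)CC1=O)CO2 | intermediate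
19 | 3-methylbut-2-en-1-yl acetate | CC(=O)OCC=C(C)C | starting material
20 | 4-[(3R)-5,7-dimethoxy-6-(3-methylbut-2-en-1-yl)-3,4-dihydro-2H-chromen-3-yl]-2-(3-methylbut-2-en-1-yl)cyclohexane-1,3-dione (epimers at C2 and C4) | COc1cc2c(c(OC)c1CC=C(C)C)C[C@H](C1CCC(=O)C(CC=C(C)C)C1=O)CO2 | intermediate
21 | 4-[(3R)-5,7-dimethoxy-6-(3-methylbut-2-en-1-yl)-3,4-dihydro-2H-chromen-3-yl]-2-(3-methylbut-2-en-1-yl)cyclohex-5-ene-1,3-dione | COc1cc2c(c(OC)c1CC=C(C)C)C[C@H](C1C=CC(=O)C(CC=C(C)C)C1=O)CO2 | intermediate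
22 | 4-[(3R)-5,7-dimethoxy-6-(3-methylbut-2-en-1-yl)-3,4-dihydro-2H-chromen-3-yl]-2-(3-methylbut-2-en-1-yl)benzene-1,3-diol | COc1cc2c(c(OC)c1CC=C(C)C)C[C@H](c1ccc(O)c(CC=C(C)C)c1O)CO2 | intermediate
23 | 2-hydroxy-5-[(3R)-5,7-dimethoxy-6-(3-methylbut-2-en-1-yl)-3,4-dihydro-2H-chromen-3-yl]-3-(3-methylbut-2-en-1-yl)cyclohexa-2,5-diene-1,4-dione | COc1cc2c(c(OC)c1CC=C(C)C)C[C@H](C1=CC(=O)C(O)=C(CC=C(C)C)C1=O)CO2 | target

**Step count and risks**

Total step count: 14. Longest linear sequence: 14 steps (from 1 to 23).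

Steps most likely to fail:

1. Step 11. The Michael addition may run through the methyl-side enolate, which would lead to the 2-substituted dione, or a second Michael addition and oligomerisation of the acrylate may consume the ketone. The fallback sets out from 12 and comes back at 18; it fixes the regiochemistry by forming the C1'–C6' bond at the lactone, which has a single α-CH2. Deprotonation of 12 with LiN(iPr)2 (THF, −78 °C) and Michael addition to tert-butyl acrylate should give tert-butyl 3-[(4R)-4-{[2,4-dimethoxy-6-(methoxymethoxy)-3-(3-methylbut-2-en-1-yl)phenyl]methyl}-2-oxooxolan-3-yl]propanoate F1 (C3 epimers, of no consequence). ZnBr2 and n-PrSH then free the phenol to give tert-butyl 3-[(4R)-4-{[6-hydroxy-2,4-dimethoxy-3-(3-methylbut-2-en-1-yl)phenyl]methyl}-2-oxooxolan-3-yl]propanoate F2. MeLi (2.2 equiv, −78 °C) should open the lactone and leave the tert-butyl ester, giving tert-butyl (5R)-4-acetyl-6-[6-hydroxy-2,4-dimethoxy-3-(3-methylbut-2-en-1-yl)phenyl]-5-(hydroxymethyl)hexanoate F3. Mitsunobu closure (PPh3, DIAD) gives tert-butyl 4-[(3R)-5,7-dimethoxy-6-(3-methylbut-2-en-1-yl)-3,4-dihydro-2H-chromen-3-yl]-5-oxohexanoate F4, and KOtBu in THF then has only the Claisen ring closure left to do, which returns to 18.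

2. Step 12. The enolate may be allylated on oxygen, may attack the tertiary end of the allyl complex, or may take a second prenyl group at C2. The fallback sets out from 18 and comes back at 22; it moves the prenylation to the aromatic stage. Compound 18 is dehydrogenated with LiN(iPr)2 and N-tert-butylbenzenesulfinimidoyl chloride as in step 13 to 4-[(3R)-5,7-dimethoxy-6-(3-methylbut-2-en-1-yl)-3,4-dihydro-2H-chromen-3-yl]benzene-1,3-diol F5. MOMCl and iPr2NEt give (3R)-3-[2,4-bis(methoxymethoxy)phenyl]-5,7-dimethoxy-6-(3-methylbut-2-en-1-yl)-3,4-dihydro-2H-chromene F6. n-BuLi (THF, 0 °C) should lithiate C3' between the two OMOM groups, and quenching with 2 gives (3R)-3-[2,4-bis(methoxymethoxy)-3-(3-methylbut-2-en-1-yl)phenyl]-5,7-dimethoxy-6-(3-methylbut-2-en-1-yl)-3,4-dihydro-2H-chromene F7. ZnBr2 and n-PrSH remove both acetals and give 22.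

3. Step 13. Dianion formation may be incomplete, or the sulfur reagent may be consumed by the amide base or transferred to C2, so that dehydrogenation stalls. The fallback sets out from 20 and comes back at 22; it replaces enolate chemistry by a Saegusa–Ito oxidation. TMSOTf and Et3N (CH2Cl2, 0 °C) convert 20 into (3R)-3-[3-(3-methylbut-2-en-1-yl)-2,4-bis(trimethylsilyloxy)cyclohexa-2,4-dien-1-yl]-5,7-dimethoxy-6-(3-methylbut-2-en-1-yl)-3,4-dihydro-2H-chromene F8. Pd(OAc)2 (MeCN, rt) then removes the silyl group from the C4 enol ether and a hydrogen from C6 by β-hydride elimination, the dienone aromatises, and mild aqueous work-up cleaves the remaining aryl silyl ether to give 22.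

**Further compounds**

F1 | step 11 | tert-butyl 3-[(4R)-4-{[2,4-dimethoxy-6-(methoxymethoxy)-3-(3-methylbut-2-en-1-yl)phenyl]methyl}-2-oxooxolan-3-yl]propanoate | COCOc1cc(OC)c(CC=C(C)C)c(OC)c1C[C@H]1COC(=O)C1CCC(=O)OC(C)(C)C
F2 | step 11 | tert-butyl 3-[(4R)-4-{[6-hydroxy-2,4-dimethoxy-3-(3-methylbut-2-en-1-yl)phenyl]methyl}-2-oxooxolan-3-yl]propanoate | COc1cc(O)c(C[C@H]2COC(=O)C2CCC(=O)OC(C)(C)C)c(OC)c1CC=C(C)C
F3 | step 11 | tert-butyl (5R)-4-acetyl-6-[6-hydroxy-2,4-dimethoxy-3-(3-methylbut-2-en-1-yl)phenyl]-5-(hydroxymethyl)hexanoate | COc1cc(O)c(C[C@H](C(CCC(=O)OC(C)(C)C)C(C)=O)CO)c(OC)c1CC=C(C)C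
F4 | step 11 | tert-butyl 4-[(3R)-5,7-dimethoxy-6-(3-methylbut-2-en-1-yl)-3,4-dihydro-2H-chromen-3-yl]-5-oxohexanoate | COc1cc2c(c(OC)c1CC=C(C)C)C[C@H](C(CCC(=O)OC(C)(C)C)C(C)=O)CO2
F5 | step 12 | 4-[(3R)-5,7-dimethoxy-6-(3-methylbut-2-en-1-yl)-3,4-dihydro-2H-chromen-3-yl]benzene-1,3-diol | COc1cc2c(c(OC)c1CC=C(C)C)C[C@H](c1ccc(O)cc1O)CO2
F6 | step 12 | (3R)-3-[2,4-bis(methoxymethoxy)phenyl]-5,7-dimethoxy-6-(3-methylbut-2-en-1-yl)-3,4-dihydro-2H-chromene | COc1cc2c(c(OC)c1CC=C(C)C)C[C@H](c1ccc(OCOC)cc1OCOC)CO2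
F7 | step 12 | (3R)-3-[2,4-bis(methoxymethoxy)-3-(3-methylbut-2-en-1-yl)phenyl]-5,7-dimethoxy-6-(3-methylbut-2-en-1-yl)-3,4-dihydro-2H-chromene | COc1cc2c(c(OC)c1CC=C(C)C)C[C@H](c1ccc(OCOC)c(CC=C(C)C)c1OCOC)CO2
F8 | step 13 | (3R)-3-[3-(3-methylbut-2-en-1-yl)-2,4-bis(trimethylsilyloxy)cyclohexa-2,4-dien-1-yl]-5,7-dimethoxy-6-(3-methylbut-2-en-1-yl)-3,4-dihydro-2H-chromene | COc1cc2c(c(OC)c1CC=C(C)C)C[C@H](C1CC=C(O[Si](C)(C)C)C(CC=C(C)C)=C1O[Si](C)(C)C)CO2
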